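The data come from a simulation with constants of no real substance, and the scatter is random.

The first reading of the south-west run puts target over other capture product at 1.20, while the sums of its first 3 readings put it lower, at 0.952. We call this number the early capture ratio s: target per other capture product, each summed over the readings up to 15.0 h.

| flask | substrate | first nucleophile | second nucleophile | remark | time |
|---|---|---|---|---|---|
| south-west | 0.10 M | 0.20 M | 0.50 M | run made earlier |  |
| flask | 0.20 M | 0.200 M | 0.500 M |  | 8.0 d |

- south-west (time / h: target / %, other capture product / %): 2.50: 6, 5; 8.00: 15, 14; 15.0: 19, 23; 20.0: 26, 26; 30.0: 28, 32; 40.0: 31, 36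

(readings scatter by 1.5 percentage points)

* ratio of target to other capture product at 15 min
* ratio of target to other capture product at 8.0 d

The two ways part, so one of them cheats. The scatter of 1.5 percentage points weighs more on the first reading of other capture product, 5%, than on the sum of 42.0%, so we take s as our reading. It reaches to 15.0 h, and the ratio reads 0.861 at 40.0 h, so a drift may lean on it a little.

The flask has the same nucleophile charges and twice the substrate. At the pace of the first reading, 15 min in the flask captures about 0.00220 M, far less than 0.200 M, so we expect s at 15 min. For 8.0 d we reckon nothing of our own.

The forecast differs from us at 15 min with 1.2, and gives 0.5 at 8.0 d, “with wide uncertainty”.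

The flask gives 0.956 at 15 min and 0.382 at 8.0 d.

    substrate ⇌ intermediate (K = 0.00300, k = 0.0656 h⁻¹)
    first nucleophile + intermediate → target (k = 144 M⁻¹ h⁻¹)
    second nucleophile + intermediate → other capture product (k = 60.3 M⁻¹ h⁻¹)
    target ⇌ isomer of the product (K = 2.80, k = 0.0213 h⁻¹)
    second nucleophile ⇌ dormant form (K = 3.20, k = 0.0372 h⁻¹)

The flask's early ratio is 1.00 times s, and the neighbouring flask with 0.50 M of substrate and the same nucleophile charges gives 0.954, or 1.00 times s. At 0.492 d target in the flask is made 3.65 times faster than it is used up, each step taken net, yet its half-life by the forward turning into isomer of the product, 1.4 d, is short against 8.0 d. At 8.0 d the making is 0.193 of the using up, and the flask holds 16.0% target against 42.0% isomer of the product.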